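**Plan**

- The last disconnection removes the two phenol protecting groups (both carried as methoxymethyl ethers).
- Ring B is then cut at C3–C3a and O1–C7a in one operation. This works because O1–C2(aryl)=C3(OMe) of ring B is the enolate of an aryl methoxymethyl ketone laid across the adjacent ring A carbons C3a and C7a.
- That leaves a 1-bromo-2-iodoarene (ring A with the prenyl group and the protected C6 oxygen) and the ketone (ring C, C2, C3 and the 3-methoxy group).
- The dihaloarene is built from 3-bromophenol (C–I, then C–prenyl, then O–MOM); the ketone by acylation of a ring C aryllithium.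
- Forward: rings A and C are bought as benzene rings; ring B is the only ring formed, in the palladium annulation, and deprotection ends the route.
- Stereochemistry: none to set. The target has no stereocentre and the prenyl double bond ends in two identical methyl groups.

Key step: step 6

Remark on the chemistry: ring A is the benzo ring (C3a to C7a), ring B the furan ring and ring C the 2-aryl ring. Intermediates 11 and 13 each carry one stereocentre, form as racemates and lose it in the same flask.

**Step 1**
Reactants: 1 3-bromophenol
Product: 2 3-bromo-4-iodophenol
Conditions: NIS, TsOH·H2O (cat.), MeCN, 0 °C to rt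
Reagents that add atoms: N-iodosuccinimide, O=C1CCC(=O)N1I
Why: Electrophilic aromatic iodination of a phenol with NIS under sulfonic acid catalysis is para-selective, and the only carbon para to the hydroxyl of 1 is C4 next to bromine, so iodine should enter there and the deactivated ring should stop at mono-iodination.

**Step 2**
Reactants: 2 3-bromo-4-iodophenol; 3 prenyl bromide (1-bromo-3-methylbut-2-ene)
Product: 5 5-bromo-4-iodo-2-(3-methylbut-2-en-1-yl)phenol, via sodium 3-bromo-4-iodophenoxide 4 (not isolated)
Conditions: NaH, toluene, 0 °C to rt; then 3, rt to 60 °C
Reagents that add atoms: none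
Why: Ortho C-alkylation of a sodium phenoxide as a tight ion pair in a non-polar solvent (phenoxide C-allylation) should put the prenyl group on C6 through its primary carbon, because the para carbon is blocked by iodine and the other ortho carbon is crowded between oxygen and bromine.

**Step 3**
Reactants: 5 5-bromo-4-iodo-2-(3-methylbut-2-en-1-yl)phenol
Product: 6 1-bromo-2-iodo-5-(methoxymethoxy)-4-(3-methylbut-2-en-1-yl)benzene
Conditions: NaH, THF, 0 °C; then MOMCl, 0 °C to rt
Reagents that add atoms: chloromethyl methyl ether, COCCl
Why: Williamson-type O-alkylation of the phenoxide with MOMCl gives an acetal ether that is inert to carbonate base and to zerovalent palladium at 110 °C, and neither the aryl halides nor the olefin are touched.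

**Step 4**
Reactants: 7 5-bromo-2-methoxyphenol
Product: 8 4-bromo-1-methoxy-2-(methoxymethoxy)benzene
Conditions: NaH, THF, 0 °C; then MOMCl, 0 °C to rt
Reagents that add atoms: chloromethyl methyl ether, COCCl
Why: The same Williamson-type MOM ether formation masks the acidic phenol so that the aryl bromide can be lithiated in the next step.

**Step 5**
Reactants: 8 4-bromo-1-methoxy-2-(methoxymethoxy)benzene; 9 N,2-dimethoxy-N-methylacetamide
Product: 12 2-methoxy-1-[4-methoxy-3-(methoxymethoxy)phenyl]ethan-1-one, via aryllithium 10 (not isolated), via tetrahedral lithium adduct 11 (not isolated)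
Conditions: n-BuLi, THF, −78 °C; then 9, −78 to 0 °C; H2O
Reagents that add atoms: none
Why: Bromine–lithium exchange at −78 °C outruns ortho-lithiation next to the MOM ether, and acylation with the N-methoxy-N-methyl amide stops at the ketone because the chelated adduct 11 collapses only on aqueous quench (Weinreb ketone synthesis).

**Step 6**
Reactants: 6 1-bromo-2-iodo-5-(methoxymethoxy)-4-(3-methylbut-2-en-1-yl)benzene; 12 2-methoxy-1-[4-methoxy-3-(methoxymethoxy)phenyl]ethan-1-one
Product: 14 3-methoxy-6-(methoxymethoxy)-2-[4-methoxy-3-(methoxymethoxy)phenyl]-5-(3-methylbut-2-en-1-yl)-1-benzofuran, via alpha-aryl ketone 13 (not isolated)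
Conditions: Pd2(dba)3 (cat.), DPEphos (cat.), Cs2CO3 (3 equiv), toluene, 110 °C
Reagents that add atoms: none
Why: Zerovalent palladium should insert into the C–I bond of 6 well before the C–Br bond, the caesium enolate of 12 (which can form only at the methoxy-bearing CH2) replaces iodide on palladium, and C–C reductive elimination gives the alpha-aryl ketone 13 with the C3–C3a bond in place. Ketone 13 is more acidic than 12 and is enolised again; insertion into the neighbouring C–Br bond and exchange of bromide for the enolate oxygen give a six-membered oxapalladacycle, and C–O reductive elimination forms O1–C7a, closing the five-membered ring B by intramolecular enolate O-arylation as an already aromatic furan. The closest known reaction type is the palladium-catalysed tandem ketone alpha-arylation and intramolecular enolate O-arylation of 1,2-dihaloarenes to 2,3-disubstituted benzofurans, for which wide-bite-angle bisphosphines with Cs2CO3 in toluene are established. No stereocentre is created, since the racemic centre of 13 becomes planar on ring closure. The step needs site selectivity between the two halogens, and halogen identity secures it: iodine reacts before bromine, which places carbon para and oxygen meta to the C6 OMOM group. The prenyl olefin cannot reach either palladated carbon for a Heck reaction and the MOM ethers are stable to the base.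

**Step 7**
Reactants: 14 3-methoxy-6-(methoxymethoxy)-2-[4-methoxy-3-(methoxymethoxy)phenyl]-5-(3-methylbut-2-en-1-yl)-1-benzofuran
Product: 15 2-(3-hydroxy-4-methoxyphenyl)-3-methoxy-5-(3-methylbut-2-en-1-yl)-1-benzofuran-6-ol
Conditions: HCl (aq, dilute), MeOH, rt to 40 °C
Reagents that add atoms: none
Why: Acid-catalysed transacetalisation of the two aryl MOM ethers with methanol (acetal cleavage) should free both phenols, while the aryl methyl ethers, the aromatic 3-methoxyfuran and, at this mild acidity and temperature, the prenyl double bond should remain intact.

**Compound list**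

1 | 3-bromophenol | Oc1cccc(Br)c1 | starting material
2 | 3-bromo-4-iodophenol | Oc1ccc(I)c(Br)c1 | intermediate
3 | prenyl bromide (1-bromo-3-methylbut-2-ene) | CC(C)=CCBr | starting material
4 | sodium 3-bromo-4-iodophenoxide | [Na+].[O-]c1ccc(I)c(Br)c1 | intermediate
5 | 5-bromo-4-iodo-2-(3-methylbut-2-en-1-yl)phenol | CC(C)=CCc1cc(I)c(Br)cc1O | intermediate
6 | 1-bromo-2-iodo-5-(methoxymethoxy)-4-(3-methylbut-2-en-1-yl)benzene | COCOc1cc(Br)c(I)cc1CC=C(C)C | intermediate
7 | 5-bromo-2-methoxyphenol | COc1ccc(Br)cc1O | starting material
8 | 4-bromo-1-methoxy-2-(methoxymethoxy)benzene | COCOc1cc(Br)ccc1OC | intermediate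
9 | N,2-dimethoxy-N-methylacetamide | COCC(=O)N(C)OC | starting material
10 | aryllithium, [4-methoxy-3-(methoxymethoxy)phenyl]lithium | [Li]c1ccc(OC)c(OCOC)c1 | intermediate
11 | tetrahedral lithium adduct, lithium 2-methoxy-1-[methoxy(methyl)amino]-1-[4-methoxy-3-(methoxymethoxy)phenyl]ethan-1-olate (racemic) | COCC(O[Li])(N(C)OC)c1ccc(OC)c(OCOC)c1 | intermediate
12 | 2-methoxy-1-[4-methoxy-3-(methoxymethoxy)phenyl]ethan-1-one | COCC(=O)c1ccc(OC)c(OCOC)c1 | intermediate
13 | alpha-aryl ketone, 2-[2-bromo-4-(methoxymethoxy)-5-(3-methylbut-2-en-1-yl)phenyl]-2-methoxy-1-[4-methoxy-3-(methoxymethoxy)phenyl]ethan-1-one (racemic) | COCOc1cc(Br)c(C(OC)C(=O)c2ccc(OC)c(OCOC)c2)cc1CC=C(C)C | intermediate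
14 | 3-methoxy-6-(methoxymethoxy)-2-[4-methoxy-3-(methoxymethoxy)phenyl]-5-(3-methylbut-2-en-1-yl)-1-benzofuran | COCOc1cc2oc(-c3ccc(OC)c(OCOC)c3)c(OC)c2cc1CC=C(C)C | intermediate
15 | 2-(3-hydroxy-4-methoxyphenyl)-3-methoxy-5-(3-methylbut-2-en-1-yl)-1-benzofuran-6-ol | COc1ccc(-c2oc3cc(O)c(CC=C(C)C)cc3c2OC)cc1O | target

Total step count: 7 steps.
Longest linear sequence: 5 steps (steps 1, 2, 3, 6 and 7, from 3-bromophenol); the ketone branch (steps 4 and 5) joins at step 6.

**Steps most likely to fail**

Step 6. The second half of the cascade may not keep pace with the first: after C-arylation at iodine, insertion into the C–Br bond and C–O reductive elimination may be slower than protodebromination or base-induced breakdown of the ketone at 110 °C, so the open-chain material accumulates or is lost. The fallback sets out from 6 and 12 and separates the two bond formations. The palladium alpha-arylation is run alone under milder conditions (Pd2(dba)3, xantphos, K3PO4, THF, 70 °C), where only the C–I bond should react, and the alpha-aryl ketone 13 is isolated. Ring B is then closed by an Ullmann-type intramolecular O-arylation of its enolate at the bromide under copper catalysis (CuI, K3PO4, DMF, 105 °C), which returns to the route at 14. This detour makes no compound that the list lacks (F0).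

Step 2. The phenoxide may react at oxygen instead of carbon, at the crowded ortho carbon between oxygen and bromine, or a second time on the product, so that the wanted mono-C6-prenyl phenol is a minor component. The fallback sets out from 2 and makes the two events separate. O-Alkylation with 3 (K2CO3, acetone, reflux) should give 2-bromo-1-iodo-4-[(3-methylbut-2-en-1-yl)oxy]benzene F1. Treatment with montmorillonite K10 clay in CH2Cl2 at 0 °C should then ionise the ether and return the prenyl cation to the free ortho carbon (acid-clay [1,3] shift, a Friedel–Crafts-type recombination with the para carbon blocked), which comes back to the route at 5.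

Step 7. Protic acid may add the C6 phenol across the prenyl double bond (closure to a 2,2-dimethylchroman), add methanol or HCl to that olefin, or hydrolyse the 3-methoxy enol ether before both acetals are gone. The fallback sets out from 14 and avoids Brønsted acid altogether. TMSOTf with 2,2'-bipyridyl in MeCN at 0 °C to rt should exchange both aryl MOM groups for silyl groups, giving 3-methoxy-5-(3-methylbut-2-en-1-yl)-6-(trimethylsilyloxy)-2-[4-methoxy-3-(trimethylsilyloxy)phenyl]-1-benzofuran F2. Its silyl ethers are then cleaved under mild base (K2CO3 cat., MeOH, rt), which comes back to the route at 15.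

**Further compounds**

F0 | step 6 | none | none
F1 | step 2 | 2-bromo-1-iodo-4-[(3-methylbut-2-en-1-yl)oxy]benzene | CC(C)=CCOc1ccc(I)c(Br)c1
F2 | step 7 | 3-methoxy-5-(3-methylbut-2-en-1-yl)-6-(trimethylsilyloxy)-2-[4-methoxy-3-(trimethylsilyloxy)phenyl]-1-benzofuran | COc1ccc(-c2oc3cc(O[Si](C)(C)C)c(CC=C(C)C)cc3c2OC)cc1O[Si](C)(C)C
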